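## The problem

Target 22 is a linear chain of five benzene rings (A to E) joined by four diaryl ether oxygens, each ring carrying four oxygens, twelve of which end as free phenols. There is no stereocentre and no other element of chirality, so nothing has to be set or relayed; the difficulty is purely regiochemical. Along the chain, ring A is bound through A1 with hydroxyls on A2, A4 and A6; ring B carries the ether to ring A on B1, the ether to ring C on B4 and hydroxyls on B3 and B5; ring C carries the ether to ring B on C1, the ether to ring D on the neighbouring C2 and hydroxyls on C3 and C5; ring D repeats ring B (D1, D4; hydroxyls on D3, D5); ring E is bound through E1 with hydroxyls on E3, E4 and E5. Every bridge therefore joins a carbon lying between two oxygenated carbons (A1, B4, C2, D4) to a more open carbon (B1, C1, D1, E1). The B4–O–C1 bridge is the worst case, with three ortho oxygen substituents (B3, B5, C2). Copper-mediated ether couplings accept the crowded ring as the phenol but only reluctantly as an electron-rich halide, so the polarity of each disconnection matters. The free polyphenol, above all pyrogallol ring E, is sensitive to air and base, so all hydroxyls travel as methyl ethers and are unveiled last. The feature that opens the key step is ring B: a phloroglucinol (oxygens on B1, B3, B5) with a fourth oxygen on B4 between two of them, which is the atom pattern of a 3-aryloxy-4-methoxy-6-methyl-2-pyranone (ring oxygen to the B1 hydroxyl, lactone carbonyl to B3, C3 to B4, C4 to B5, the methyl carbon to B2).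

## Retrosynthesis

**Unveiling.** Target 22 is traced back to its undecamethyl ether 21 by cutting eleven O–CH3 bonds. Methyl is chosen over benzyl because every bought building block (1, 2, 4, 17) is already a methyl ether and because methyl ethers survive peracid, base, hydrogenolysis and the carbenoid step. The forward reaction must cleave alkyl–oxygen bonds only and leave the four aryl–O–aryl bridges intact.

**Ring A.** Phenol 21 comes from aldehyde 19 by Baeyer–Villiger oxidation, 19 from phenol 18 by methylation, and 18 from resorcinol 16 and bromide 17 by cutting the A1–O bond. The oxygen must stay on B1, because B1 leaves the key step as a phenol; the opposite cut (O–B1) would need 16 as an electrophile. Ring A therefore has to be the halide with the leaving group between two methoxy groups, and the para-formyl group of 17 serves twice: it activates this crowded bromide and it is the masked A4 oxygen. The coupling must pick the open B1 hydroxyl of 16 over the B3 hydroxyl that lies next to the bulky aryloxy group.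

**Ring B (key cut).** Resorcinol 16 is unravelled at the B2–B3 bond to pyranone 14, an isomer of 16. The neighbouring cut, through the B4–O–C1 ether, would demand a coupling that creates a diaryl ether with three ortho oxygen substituents from two electron-rich partners; cutting inside the ring avoids this altogether. The precursor is simpler by one carbocycle, and the forward step has to open the lactone and close the chain again through carbon.

**The crowded ether.** Pyranone 14 comes from hydroxypyranone 13 by O-methylation, and 13 is cut at the bond between the phenol oxygen and pyranone C3 into phenol 10 and diazo compound 12, which is one diazo transfer away from bought lactone 11. A carbenoid O–H insertion is asked for; it forms the most hindered C–O bond of the molecule at a stage where the carbon partner is a small planar ring, not a hexasubstituted benzene.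

**Ring C to ring D.** Phenol 10 comes from benzyl ether 9 by hydrogenolysis, and 9 is cut at the D1–O bond into phenol 8 and bromide 3. This polarity puts the crowded ring C2 oxygen on the nucleophile and the leaving group on the open D1 carbon; the opposite cut would need a ring C halide flanked by two oxygens. Attaching rings D and E before ring B is built lets one benzyl group do all the protecting-group work on ring C.

**Ring C.** Phenol 8 comes from aldehyde 6 by Baeyer–Villiger oxidation, the aldehyde carbon becoming the C2 oxygen, and 6 from bought salicylaldehyde 4 and benzyl bromide 5. The benzyl ether keeps the future C1 oxygen silent during the coupling and releases it under neutral conditions.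

**Rings D and E.** Bromide 3 is cut at the E1–O bond into phenol 1 and boronic acid 2, again with the crowded oxygen (D4) on the nucleophile. The forward reaction must leave the C–Br bond of 1 untouched, since it is the handle for the next coupling.

## Roads not taken

**Alternative 1: central ring C by Danheiser benzannulation.**
- Cut: through ring C itself (C3–C4 and C5–C6, with C2–C3 opening and re-forming). This leaves cyclobutenone A2, which carries the A–B aryloxy group on its vinylic carbon and the D–E aryloxy group on its saturated carbon, and silyl ynol ether A3.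
- Forward: heating A2 with A3 would pass through a vinylketene, a [2+2] adduct and a 6π closure to pentamer A1, with ring C as C3 phenol and C5 silyl ether.
- Merits: it is the most convergent of the four plans. Both ethers of ring C, including the tri-ortho B4–O–C1 bridge, are in place before the ring exists, and the mechanism fixes the oxygen pattern.
- Weak points: A2 has no simple preparation. It would itself come from a ketene and ynol ether derived from hindered, electron-rich phenols, and its α-aryloxy group is a potential leaving group under the thermal conditions. The A–B arm still needs the A1–O ether from a crowded electrophile. The phenol/silyl ether differentiation in A1 buys nothing, since both oxygens end as hydroxyl.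
- Comparison: in convergence and longest linear sequence this road would beat the chosen one if A2 were at hand. The chosen route sets against it that every intermediate derives from bought methoxyarenes by precedented reaction types, and that its one uncertain step (14 to 16) acts on an easily made substrate.

**Alternative 2: ring A from an aryloxymalonate.**
- Cut: A1–A6 and A3–A4, unravelling ring A to malonate A5, whose central carbon already carries the ring B oxygen, and keto diester A6.
- Forward: double Claisen acylation under alkoxide with heating would give phloroglucinol diester A4.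
- Merits: it makes the A1–O–B1 ether without any coupling, from cheap reagents, by the same logic as the chosen key step (the crowded ring is grown on the oxygen). For ring A alone it is arguably better than steps 10 to 12 of the chosen route.
- Weak points: A5 has an acidic C–H that alkoxide removes, which blunts it as a double acylating agent. A4 needs ester hydrolysis, decarboxylation and renewed methylation of three hydroxyls. Decisively, the ring synthesis is spent at the chain end, where the ether has only two ortho substituents, and the tri-ortho B4–O–C1 bridge is left to a coupling of the debenzylated B4 phenol with a ring C electrophile bearing an ortho oxygen.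
- Comparison: the chosen plan uses its ring synthesis on the one ether that coupling cannot easily make, and its ring closure is intramolecular.

**Alternative 3: ring B oxygens from a trifluorobenzaldehyde in one pot.**
- Cut: three C–O bonds at ring B (O–B1, B3–O, B5–O), so that ring B arrives as aldehyde A8 and ring A as phenol A9.
- Forward: the phenoxide of A9 displaces the para fluoride and methoxide the two ortho fluorides in the same flask, giving aldehyde A7; a Dakin oxidation would then turn the formyl carbon into the B4 hydroxyl.
- Merits: it is very short. The crowded ring A enters as the nucleophile, the favourable polarity, and one pot sets the whole oxygen pattern of ring B. For the A–B ether it is clearly shorter and more reliable than steps 9 to 12 here.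
- Weak points: the first substitution has to choose para over ortho fluoride with a bulky phenoxide. The sequence stops being iterative at the hardest bond: the B4 phenol, between two methoxy groups, would have to be joined to a ring C electrophile with an oxygen next to its leaving group, and ring C's 1,2-diether pattern cannot come from a para-selective fluoride displacement.
- Comparison: the chosen route borrows the same polarity for its own outer ethers (steps 1 and 4) and sets the de novo construction of the B4–O–C1 ether against the shortness of this road.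

Key step: step 9

## Route

Remark on the chemistry: 22 has no stereocentre; the only stereochemical element in the route is the Z enol ether of the transient ester 15, inherited from the pyranone ring.

Shorthand in the names below: ArO = 2-[3,5-dimethoxy-4-(3,4,5-trimethoxyphenoxy)phenoxy]-3,5-dimethoxyphenoxy, i.e. the permethylated rings C, D and E bound through the oxygen on C1. Full names are in the compound list.

Step 1
Reactants: 1 4-bromo-2,6-dimethoxyphenol; 2 (3,4,5-trimethoxyphenyl)boronic acid
Product: 3 5-bromo-1,3-dimethoxy-2-(3,4,5-trimethoxyphenoxy)benzene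
Conditions: Cu(OAc)2 (1 equiv), pyridine, 4 Å MS, CH2Cl2, air, rt
Reagents that add atoms: none
Why: Chan–Lam coupling: the aryl group of 2 is transferred to copper, the phenoxide of 1 binds, and reductive elimination from trivalent copper gives the ether; this oxidative coupling is a standard way to arylate a phenol flanked by two ortho substituents, it runs at room temperature where the C–Br bond is inert, and air returns the copper to its divalent state.

Step 2
Reactants: 4 2-hydroxy-4,6-dimethoxybenzaldehyde; 5 benzyl bromide
Product: 6 2-(benzyloxy)-4,6-dimethoxybenzaldehyde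
Conditions: K2CO3, DMF, 60 °C
Reagents that add atoms: none
Why: Williamson ether synthesis on the chelated ortho-hydroxyl; the benzyl ether masks the future C1 oxygen until the C2–O–D1 ether is in place.

Step 3
Reactants: 6 2-(benzyloxy)-4,6-dimethoxybenzaldehyde
Product: 8 2-(benzyloxy)-4,6-dimethoxyphenol, via aryl formate 7 (not isolated)
Conditions: mCPBA, CH2Cl2, 0 °C to rt; then K2CO3 (cat.), MeOH, rt
Reagents that add atoms: mCPBA (3-chloroperoxybenzoic acid), OOC(=O)c1cccc(Cl)c1
Why: Baeyer–Villiger oxidation (Dakin-type): with three ortho/para alkoxy donors the aryl group migrates in preference to hydride to give formate 7, which is methanolysed in the same flask; the inserted oxygen is the future C2 oxygen.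

Step 4
Reactants: 8 2-(benzyloxy)-4,6-dimethoxyphenol; 3 5-bromo-1,3-dimethoxy-2-(3,4,5-trimethoxyphenoxy)benzene
Product: 9 1-(benzyloxy)-2-[3,5-dimethoxy-4-(3,4,5-trimethoxyphenoxy)phenoxy]-3,5-dimethoxybenzene
Conditions: CuI (10 mol%), picolinic acid (20 mol%), K3PO4, DMSO, 90 °C, argon
Reagents that add atoms: none
Why: Ullmann-type diaryl ether synthesis with a CuI/picolinic acid catalyst, a system suited to phenols with two ortho substituents; the crowded partner is the nucleophile and bromide 3 is open at the reacting carbon, the favourable polarity for copper catalysis.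

Step 5
Reactants: 9 1-(benzyloxy)-2-[3,5-dimethoxy-4-(3,4,5-trimethoxyphenoxy)phenoxy]-3,5-dimethoxybenzene
Product: 10 ArOH, 2-[3,5-dimethoxy-4-(3,4,5-trimethoxyphenoxy)phenoxy]-3,5-dimethoxyphenol
Conditions: H2 (1 atm), 10% Pd/C, EtOAc–MeOH, rt
Reagents that add atoms: none
Why: Hydrogenolysis of the benzyl ether; methyl and diaryl ethers are inert and the C1 phenol is released under neutral conditions.

Step 6
Reactants: 11 4-hydroxy-6-methyl-2H-pyran-2-one
Product: 12 3-diazo-6-methyl-2H-pyran-2,4(3H)-dione
Conditions: p-ABSA, Et3N, MeCN, 0 °C to rt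
Reagents that add atoms: p-ABSA (4-acetamidobenzenesulfonyl azide), CC(=O)Nc1ccc(cc1)S(=O)(=O)N=[N+]=[N-]
Why: Regitz diazo transfer to the acidic C3 position of the cyclic 1,3-dicarbonyl tautomer of 11; the sulfonamide by-product is removed by basic wash.

Step 7
Reactants: 10 ArOH; 12 3-diazo-6-methyl-2H-pyran-2,4(3H)-dione
Product: 13 3-(ArO)-4-hydroxy-6-methyl-2H-pyran-2-one
Conditions: Rh2(OAc)4 (2 mol%), ClCH2CH2Cl, 80 °C, slow addition of 12
Reagents that add atoms: none
Why: Rhodium carbenoid O–H insertion: Rh2(OAc)4 turns 12 into an electrophilic carbenoid that is captured by the phenol oxygen (oxonium ylide, then proton shift), a known route from cyclic 2-diazo-1,3-diones and phenols to 2-aryloxy-1,3-dicarbonyl compounds; the insertion is little affected by the ortho aryloxy group of 10, and the product enolises to the 4-hydroxy-2-pyranone.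

Step 8
Reactants: 13 3-(ArO)-4-hydroxy-6-methyl-2H-pyran-2-one
Product: 14 3-(ArO)-4-methoxy-6-methyl-2H-pyran-2-one
Conditions: Me2SO4, K2CO3, acetone, reflux
Reagents that add atoms: dimethyl sulfate, COS(=O)(=O)OC
Why: O-Methylation of the vinylogous acid under the standard conditions that convert 4-hydroxy-6-methyl-2-pyranones into 4-methoxy-2-pyranones rather than the 2-methoxy-4-pyranone isomers; C3 is fully substituted, so C-methylation would break the conjugation and is disfavoured.

Step 9
Reactants: 14 3-(ArO)-4-methoxy-6-methyl-2H-pyran-2-one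
Product: 16 4-(ArO)-5-methoxybenzene-1,3-diol, via open-chain keto ester 15 (not isolated)
Conditions: Mg(OMe)2 (4 equiv), MeOH, reflux, argon; then 1 M HCl
Reagents that add atoms: magnesium methoxide, CO[Mg]OC (its methoxide becomes the ester methoxy group of 15 and is expelled again on ring closure; 16 retains no reagent atom)
Why: Magnesium methoxide adds to the lactone carbonyl of 14 and the ring oxygen leaves as the enolate of a methyl ketone, giving the Z keto ester 15 as its magnesium chelate; equilibration then produces the terminal (methyl) enolate, which attacks the ester carbon, methoxide is expelled and the cyclohexenedione tautomerises to resorcinol 16 (Claisen condensation, new B2–B3 bond). The closest known reaction type is the base-mediated ring opening and Claisen recyclisation of 4-methoxy-6-methyl-2-pyranones to 5-methoxyresorcinols; here the pyranone merely carries an additional 3-aryloxy group. Ring B closes by a 6-(enolendo)-exo-trig acyl substitution and no stereocentre is formed. Three selectivities are needed: addition at the lactone carbonyl and not at C4 or C6, closure of the enolate through carbon and not oxygen, and closure through the methyl carbon. Exchange at C4 is degenerate (methoxide for methoxide), oxygen closure only returns 14, and the internal CH2 enolate has no ring size open to it, so all unproductive paths are reversible while aromatisation to the magnesium phenoxide of 16 is not. The Z enol ether fixed by the former ring holds ester and ketone chain cis, C3 bears no hydrogen so the ester side cannot enolise, and magnesium chelation of the ester and enolate oxygens favours carbon–carbon closure. Aryl and methyl ethers are inert to methoxide; the electron-rich product is handled under argon.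

Step 10
Reactants: 16 4-(ArO)-5-methoxybenzene-1,3-diol; 17 4-bromo-3,5-dimethoxybenzaldehyde
Product: 18 4-[4-(ArO)-3-hydroxy-5-methoxyphenoxy]-3,5-dimethoxybenzaldehyde
Conditions: 17 (1.0 equiv), CuI (10 mol%), picolinic acid (20 mol%), K3PO4, DMSO, 90 °C, argon
Reagents that add atoms: none
Why: Ullmann-type coupling; the para-formyl group makes bromide 17 electron-poor enough for oxidative addition despite its two flanking methoxy groups, and only the open B1 phenoxide leads to an ether with two ortho substituents, whereas reaction at B3 would create one with three next to the bulky C–D–E unit; one equivalent of 17 limits double arylation.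

Step 11
Reactants: 18 4-[4-(ArO)-3-hydroxy-5-methoxyphenoxy]-3,5-dimethoxybenzaldehyde
Product: 19 4-[4-(ArO)-3,5-dimethoxyphenoxy]-3,5-dimethoxybenzaldehyde
Conditions: MeI, K2CO3, DMF, rt
Reagents that add atoms: iodomethane, CI
Why: Williamson methylation of the remaining B3 phenol, so that no free electron-rich phenol meets the peracid in the next step; the non-enolisable aldehyde tolerates K2CO3.

Step 12
Reactants: 19 4-[4-(ArO)-3,5-dimethoxyphenoxy]-3,5-dimethoxybenzaldehyde
Product: 21 4-[4-(ArO)-3,5-dimethoxyphenoxy]-3,5-dimethoxyphenol, via aryl formate 20 (not isolated)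
Conditions: mCPBA, CH2Cl2, 0 °C; then K2CO3 (cat.), MeOH, rt
Reagents that add atoms: mCPBA (3-chloroperoxybenzoic acid), OOC(=O)c1cccc(Cl)c1
Why: Baeyer–Villiger oxidation and formate methanolysis; the para-aryloxy donor favours aryl over hydride migration, as in the conversion of 3,4,5-trialkoxybenzaldehydes into phenols, and the aldehyde should react with the peracid at 0 °C faster than the fully etherified rings.

Step 13
Reactants: 21 4-[4-(ArO)-3,5-dimethoxyphenoxy]-3,5-dimethoxyphenol
Product: 22 2-(4-{2-[3,5-dihydroxy-4-(3,4,5-trihydroxyphenoxy)phenoxy]-3,5-dihydroxyphenoxy}-3,5-dihydroxyphenoxy)benzene-1,3,5-triol (target, CNP0227069.0)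
Conditions: BBr3 (excess), CH2Cl2, −78 °C to rt; then MeOH, H2O, under argon
Reagents that add atoms: none
Why: Lewis acid ether cleavage: BBr3 complexes each methoxy oxygen and bromide attacks the methyl carbon, so all eleven methyl ethers fall while the four diaryl ether bonds, which offer no sp3 carbon, stay intact; quench and isolation under argon protect pyrogallol ring E.

## Compound list

1 | 4-bromo-2,6-dimethoxyphenol | COc1cc(Br)cc(OC)c1O | starting material
2 | (3,4,5-trimethoxyphenyl)boronic acid | COc1cc(cc(OC)c1OC)B(O)O | starting material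
3 | 5-bromo-1,3-dimethoxy-2-(3,4,5-trimethoxyphenoxy)benzene | COc1cc(Br)cc(OC)c1Oc1cc(OC)c(OC)c(OC)c1 | intermediate
4 | 2-hydroxy-4,6-dimethoxybenzaldehyde | COc1cc(O)c(C=O)c(OC)c1 | starting material
5 | benzyl bromide | BrCc1ccccc1 | starting material
6 | 2-(benzyloxy)-4,6-dimethoxybenzaldehyde | COc1cc(OCc2ccccc2)c(C=O)c(OC)c1 | intermediate
7 | 2-(benzyloxy)-4,6-dimethoxyphenyl formate | COc1cc(OCc2ccccc2)c(OC=O)c(OC)c1 | intermediate (not isolated)
8 | 2-(benzyloxy)-4,6-dimethoxyphenol | COc1cc(OCc2ccccc2)c(O)c(OC)c1 | intermediate
9 | 1-(benzyloxy)-2-[3,5-dimethoxy-4-(3,4,5-trimethoxyphenoxy)phenoxy]-3,5-dimethoxybenzene | COc1cc(OCc2ccccc2)c(Oc2cc(OC)c(Oc3cc(OC)c(OC)c(OC)c3)c(OC)c2)c(OC)c1 | intermediate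
10 | 2-[3,5-dimethoxy-4-(3,4,5-trimethoxyphenoxy)phenoxy]-3,5-dimethoxyphenol | COc1cc(O)c(Oc2cc(OC)c(Oc3cc(OC)c(OC)c(OC)c3)c(OC)c2)c(OC)c1 | intermediate
11 | 4-hydroxy-6-methyl-2H-pyran-2-one | CC1=CC(O)=CC(=O)O1 | starting material
12 | 3-diazo-6-methyl-2H-pyran-2,4(3H)-dione | CC1=CC(=O)C(=[N+]=[N-])C(=O)O1 | intermediate
13 | 3-{2-[3,5-dimethoxy-4-(3,4,5-trimethoxyphenoxy)phenoxy]-3,5-dimethoxyphenoxy}-4-hydroxy-6-methyl-2H-pyran-2-one | CC1=CC(O)=C(Oc2cc(OC)cc(OC)c2Oc2cc(OC)c(Oc3cc(OC)c(OC)c(OC)c3)c(OC)c2)C(=O)O1 | intermediate
14 | 3-{2-[3,5-dimethoxy-4-(3,4,5-trimethoxyphenoxy)phenoxy]-3,5-dimethoxyphenoxy}-4-methoxy-6-methyl-2H-pyran-2-one | CC1=CC(OC)=C(Oc2cc(OC)cc(OC)c2Oc2cc(OC)c(Oc3cc(OC)c(OC)c(OC)c3)c(OC)c2)C(=O)O1 | intermediate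
15 | methyl (2Z)-2-{2-[3,5-dimethoxy-4-(3,4,5-trimethoxyphenoxy)phenoxy]-3,5-dimethoxyphenoxy}-3-methoxy-5-oxohex-2-enoate | COC(=O)/C(Oc1cc(OC)cc(OC)c1Oc1cc(OC)c(Oc2cc(OC)c(OC)c(OC)c2)c(OC)c1)=C(\CC(C)=O)OC | intermediate (not isolated)
16 | 4-{2-[3,5-dimethoxy-4-(3,4,5-trimethoxyphenoxy)phenoxy]-3,5-dimethoxyphenoxy}-5-methoxybenzene-1,3-diol | COc1cc(O)cc(O)c1Oc1cc(OC)cc(OC)c1Oc1cc(OC)c(Oc2cc(OC)c(OC)c(OC)c2)c(OC)c1 | intermediate
17 | 4-bromo-3,5-dimethoxybenzaldehyde | COc1cc(C=O)cc(OC)c1Br | starting material
18 | 4-(4-{2-[3,5-dimethoxy-4-(3,4,5-trimethoxyphenoxy)phenoxy]-3,5-dimethoxyphenoxy}-3-hydroxy-5-methoxyphenoxy)-3,5-dimethoxybenzaldehyde | O=Cc1cc(OC)c(Oc2cc(O)c(Oc3cc(OC)cc(OC)c3Oc3cc(OC)c(Oc4cc(OC)c(OC)c(OC)c4)c(OC)c3)c(OC)c2)c(OC)c1 | intermediate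
19 | 4-(4-{2-[3,5-dimethoxy-4-(3,4,5-trimethoxyphenoxy)phenoxy]-3,5-dimethoxyphenoxy}-3,5-dimethoxyphenoxy)-3,5-dimethoxybenzaldehyde | O=Cc1cc(OC)c(Oc2cc(OC)c(Oc3cc(OC)cc(OC)c3Oc3cc(OC)c(Oc4cc(OC)c(OC)c(OC)c4)c(OC)c3)c(OC)c2)c(OC)c1 | intermediate
20 | 4-(4-{2-[3,5-dimethoxy-4-(3,4,5-trimethoxyphenoxy)phenoxy]-3,5-dimethoxyphenoxy}-3,5-dimethoxyphenoxy)-3,5-dimethoxyphenyl formate | O=COc1cc(OC)c(Oc2cc(OC)c(Oc3cc(OC)cc(OC)c3Oc3cc(OC)c(Oc4cc(OC)c(OC)c(OC)c4)c(OC)c3)c(OC)c2)c(OC)c1 | intermediate (not isolated)
21 | 4-(4-{2-[3,5-dimethoxy-4-(3,4,5-trimethoxyphenoxy)phenoxy]-3,5-dimethoxyphenoxy}-3,5-dimethoxyphenoxy)-3,5-dimethoxyphenol | Oc1cc(OC)c(Oc2cc(OC)c(Oc3cc(OC)cc(OC)c3Oc3cc(OC)c(Oc4cc(OC)c(OC)c(OC)c4)c(OC)c3)c(OC)c2)c(OC)c1 | intermediate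
22 | 2-(4-{2-[3,5-dihydroxy-4-(3,4,5-trihydroxyphenoxy)phenoxy]-3,5-dihydroxyphenoxy}-3,5-dihydroxyphenoxy)benzene-1,3,5-triol | Oc1cc(O)c(Oc2cc(O)c(Oc3cc(O)cc(O)c3Oc3cc(O)c(Oc4cc(O)c(O)c(O)c4)c(O)c3)c(O)c2)c(O)c1 | target

## Step count and risks

Total step count: 13. Longest linear sequence: 11 steps (from 4 through steps 2 to 5 and 7 to 13); steps 1 and 6 are side branches.

**Step 9 (key step).** The most likely failure is ring opening without carbon–carbon closure. The ester carbonyl of 15 is shielded by the bulky 2-aryloxy group, so the open chain may linger and be lost through enol ether cleavage or ester hydrolysis, or simply revert to 14 by oxygen closure. The fallback sets out from 10 and builds ring B as a phloroglucinol instead: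
- alkylation of 10 with diethyl bromomalonate (K2CO3, acetone) should give diethyl 2-{2-[3,5-dimethoxy-4-(3,4,5-trimethoxyphenoxy)phenoxy]-3,5-dimethoxyphenoxy}propanedioate F1;
- double Claisen condensation with diethyl 3-oxopentanedioate (NaOEt, EtOH, reflux) should give diethyl 5-(ArO)-2,4,6-trihydroxybenzene-1,3-dicarboxylate F2;
- saponification and decarboxylation (aqueous NaOH, reflux, then acid) should give 2-(ArO)benzene-1,3,5-triol F3;
- copper-catalysed coupling with 17 at the open B1 hydroxyl, under the conditions of step 10, should give 4-[4-(ArO)-3,5-dihydroxyphenoxy]-3,5-dimethoxybenzaldehyde F4;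
- twofold methylation (MeI, K2CO3, DMF) comes back to the route at 19.

**Step 7.** The electrophilic carbenoid may attack the very electron-rich aromatic rings of 10 (aromatic substitution or Buchner-type addition) or undergo Wolff rearrangement instead of inserting into the O–H bond. The fallback sets out from 10 and makes the same bond by substitution, then builds the pyranone around it:
- alkylation with ethyl 2-chloro-3-oxobutanoate (K2CO3, acetone) should give racemic ethyl 2-(ArO)-3-oxobutanoate F5;
- its dianion (NaH, then n-BuLi, THF) is acylated at the methyl carbon with N-methoxy-N-methylacetamide to give ethyl 2-(ArO)-3,5-dioxohexanoate F6;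
- lactonisation (DBU, toluene, reflux) comes back to the route at 13.

**Step 10.** Oxidative addition into a bromide flanked by two methoxy groups is slow. Forcing the reaction invites loss of site selectivity (arylation at B3 or at both phenols) and reduction of 17. The fallback sets out from 16 and removes the selectivity question before the coupling:
- silylation of the open B1 hydroxyl (iPr3SiCl, imidazole, DMF, 0 °C) should give 2-(ArO)-3-methoxy-5-[tri(propan-2-yl)silyloxy]phenol F7;
- methylation of B3 (MeI, K2CO3, acetone) should give [4-(ArO)-3,5-dimethoxyphenoxy]tri(propan-2-yl)silane F8;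
- desilylation (Bu4NF, THF) should give 4-(ArO)-3,5-dimethoxyphenol F9;
- with a single phenol left, the coupling with excess 17 can be driven hard (copper as in step 10, or Pd(OAc)2 with a bulky biarylphosphine and K3PO4 in toluene) and comes back to the route at 19, so step 11 is no longer needed.

**Step 12.** The peracid may oxidise the electron-rich tetra-alkoxy rings (ring hydroxylation, quinone formation), or hydride may migrate instead of aryl to give the benzoic acid. The fallback sets out from 16 and brings ring A in at its final oxidation level. Copper-catalysed coupling with 2-iodo-1,3,5-trimethoxybenzene (CuI, picolinic acid, K3PO4, DMSO) should give 2-(ArO)-3-methoxy-5-(2,4,6-trimethoxyphenoxy)phenol F10. Demethylation with BBr3 as in step 13 comes back to the route at 22. The price is a less reactive, electron-rich iodide in the coupling.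

**Step 4.** The di-ortho-alkoxy phenoxide of 8 is very electron-rich and may be consumed by oxidative self-coupling, or the bromide may be reduced before the ether forms. The fallback sets out from 3 and reverses the roles, as in step 1. Bromine–lithium exchange (n-BuLi, THF, −78 °C), B(OiPr)3 and aqueous acid should give [3,5-dimethoxy-4-(3,4,5-trimethoxyphenoxy)phenyl]boronic acid F11. Chan–Lam coupling with 8 (Cu(OAc)2, pyridine, 4 Å MS, CH2Cl2, air) comes back to the route at 9.

## Further compounds

F1 | step 9 | diethyl 2-{2-[3,5-dimethoxy-4-(3,4,5-trimethoxyphenoxy)phenoxy]-3,5-dimethoxyphenoxy}propanedioate | CCOC(=O)C(Oc1cc(OC)cc(OC)c1Oc1cc(OC)c(Oc2cc(OC)c(OC)c(OC)c2)c(OC)c1)C(=O)OCC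
F2 | step 9 | diethyl 5-{2-[3,5-dimethoxy-4-(3,4,5-trimethoxyphenoxy)phenoxy]-3,5-dimethoxyphenoxy}-2,4,6-trihydroxybenzene-1,3-dicarboxylate | CCOC(=O)c1c(O)c(C(=O)OCC)c(O)c(Oc2cc(OC)cc(OC)c2Oc2cc(OC)c(Oc3cc(OC)c(OC)c(OC)c3)c(OC)c2)c1O
F3 | step 9 | 2-{2-[3,5-dimethoxy-4-(3,4,5-trimethoxyphenoxy)phenoxy]-3,5-dimethoxyphenoxy}benzene-1,3,5-triol | Oc1cc(O)c(Oc2cc(OC)cc(OC)c2Oc2cc(OC)c(Oc3cc(OC)c(OC)c(OC)c3)c(OC)c2)c(O)c1
F4 | step 9 | 4-(4-{2-[3,5-dimethoxy-4-(3,4,5-trimethoxyphenoxy)phenoxy]-3,5-dimethoxyphenoxy}-3,5-dihydroxyphenoxy)-3,5-dimethoxybenzaldehyde | O=Cc1cc(OC)c(Oc2cc(O)c(Oc3cc(OC)cc(OC)c3Oc3cc(OC)c(Oc4cc(OC)c(OC)c(OC)c4)c(OC)c3)c(O)c2)c(OC)c1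
F5 | step 7 | ethyl 2-{2-[3,5-dimethoxy-4-(3,4,5-trimethoxyphenoxy)phenoxy]-3,5-dimethoxyphenoxy}-3-oxobutanoate (racemic) | CCOC(=O)C(Oc1cc(OC)cc(OC)c1Oc1cc(OC)c(Oc2cc(OC)c(OC)c(OC)c2)c(OC)c1)C(C)=O
F6 | step 7 | ethyl 2-{2-[3,5-dimethoxy-4-(3,4,5-trimethoxyphenoxy)phenoxy]-3,5-dimethoxyphenoxy}-3,5-dioxohexanoate (racemic) | CCOC(=O)C(Oc1cc(OC)cc(OC)c1Oc1cc(OC)c(Oc2cc(OC)c(OC)c(OC)c2)c(OC)c1)C(=O)CC(C)=O
F7 | step 10 | 2-{2-[3,5-dimethoxy-4-(3,4,5-trimethoxyphenoxy)phenoxy]-3,5-dimethoxyphenoxy}-3-methoxy-5-[tri(propan-2-yl)silyloxy]phenol | COc1cc(O[Si](C(C)C)(C(C)C)C(C)C)cc(O)c1Oc1cc(OC)cc(OC)c1Oc1cc(OC)c(Oc2cc(OC)c(OC)c(OC)c2)c(OC)c1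
F8 | step 10 | (4-{2-[3,5-dimethoxy-4-(3,4,5-trimethoxyphenoxy)phenoxy]-3,5-dimethoxyphenoxy}-3,5-dimethoxyphenoxy)tri(propan-2-yl)silane | COc1cc(O[Si](C(C)C)(C(C)C)C(C)C)cc(OC)c1Oc1cc(OC)cc(OC)c1Oc1cc(OC)c(Oc2cc(OC)c(OC)c(OC)c2)c(OC)c1
F9 | step 10 | 4-{2-[3,5-dimethoxy-4-(3,4,5-trimethoxyphenoxy)phenoxy]-3,5-dimethoxyphenoxy}-3,5-dimethoxyphenol | COc1cc(O)cc(OC)c1Oc1cc(OC)cc(OC)c1Oc1cc(OC)c(Oc2cc(OC)c(OC)c(OC)c2)c(OC)c1
F10 | step 12 | 2-{2-[3,5-dimethoxy-4-(3,4,5-trimethoxyphenoxy)phenoxy]-3,5-dimethoxyphenoxy}-3-methoxy-5-(2,4,6-trimethoxyphenoxy)phenol | COc1cc(OC)c(Oc2cc(O)c(Oc3cc(OC)cc(OC)c3Oc3cc(OC)c(Oc4cc(OC)c(OC)c(OC)c4)c(OC)c3)c(OC)c2)c(OC)c1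
F11 | step 4 | [3,5-dimethoxy-4-(3,4,5-trimethoxyphenoxy)phenyl]boronic acid | COc1cc(cc(OC)c1Oc1cc(OC)c(OC)c(OC)c1)B(O)O
A1 | alternative 1 | 2-[3,5-dimethoxy-4-(3,4,5-trimethoxyphenoxy)phenoxy]-3-[2,6-dimethoxy-4-(2,4,6-trimethoxyphenoxy)phenoxy]-5-[tri(propan-2-yl)silyloxy]phenol | COc1cc(OC)c(Oc2cc(OC)c(Oc3cc(O[Si](C(C)C)(C(C)C)C(C)C)cc(O)c3Oc3cc(OC)c(Oc4cc(OC)c(OC)c(OC)c4)c(OC)c3)c(OC)c2)c(OC)c1
A2 | alternative 1 | 3-[2,6-dimethoxy-4-(2,4,6-trimethoxyphenoxy)phenoxy]-4-[3,5-dimethoxy-4-(3,4,5-trimethoxyphenoxy)phenoxy]cyclobut-2-en-1-one (racemic) | O=C1C=C(Oc2c(OC)cc(Oc3c(OC)cc(OC)cc3OC)cc2OC)C1Oc1cc(OC)c(Oc2cc(OC)c(OC)c(OC)c2)c(OC)c1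
A3 | alternative 1 | (ethynyloxy)tri(propan-2-yl)silane | C#CO[Si](C(C)C)(C(C)C)C(C)C
A4 | alternative 2 | dimethyl 5-[4-(benzyloxy)-3,5-dimethoxyphenoxy]-2,4,6-trihydroxybenzene-1,3-dicarboxylate | COC(=O)c1c(O)c(Oc2cc(OC)c(OCc3ccccc3)c(OC)c2)c(O)c(C(=O)OC)c1O
A5 | alternative 2 | dimethyl 2-[4-(benzyloxy)-3,5-dimethoxyphenoxy]propanedioate | COC(=O)C(Oc1cc(OC)c(OCc2ccccc2)c(OC)c1)C(=O)OC
A6 | alternative 2 | dimethyl 3-oxopentanedioate | COC(=O)CC(=O)CC(=O)OC
A7 | alternative 3 | 2,6-dimethoxy-4-(2,4,6-trimethoxyphenoxy)benzaldehyde | COc1cc(OC)c(Oc2cc(OC)c(C=O)c(OC)c2)c(OC)c1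
A8 | alternative 3 | 2,4,6-trifluorobenzaldehyde | O=Cc1c(F)cc(F)cc1F
A9 | alternative 3 | 2,4,6-trimethoxyphenol | COc1cc(OC)c(O)c(OC)c1
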